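**Plan**

1. The side rings are numbered C1 (carries the bridge CH2), C2 (OH), C3 (CH3), C4 (OMe), C5 (butyryl), C6 (OH). The retrosynthesis cuts C3–C4 and C5–C6 in both side rings at once, then the two bridge CH2–C1 bonds, then the two formyl and the butyryl C–C bonds of the central ring.
2. This cut is possible because C4(OMe)–C5(COPr) is the triple bond of 1-methoxyhex-1-yn-3-one, while C6–C1–C2–C3, with its CH2 branch on C1 and CH3 on C3, is a 2-(arylmethyl)-3-oxopentanoate, i.e. a 1-methoxy-1,3-bis(silyloxy)diene.
3. Forward: phloroglucinol is butyrylated, diformylated and O-benzylated (central ring complete). Both aldehydes are condensed with methyl 3-oxopentanoate and reduced, and both arms are turned into silyloxydienes. The two side rings are then closed together by [4+2] benzannulation with the ynone, and hydrogenolysis ends the route.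
4. The ynone is made in two steps from methoxyacetylide and butanal.
5. Agrimol C has no stereocentre; centres and double-bond geometries that arise on the way are uncontrolled and vanish on oxidation, enolisation or aromatisation.

Key step: step 10

Remark on the chemistry: compounds 13 to 17 are carried as mixtures of alkene, enol ether or diastereo-isomers; this is assumed to be harmless because each of these elements is lost by step 10.

**Route**

Step 1
Reactants: 1 chloroacetaldehyde dimethyl acetal (2-chloro-1,1-dimethoxyethane); 2 butanal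
Product: 4 1-methoxyhex-1-yn-3-ol (racemic), via lithium methoxyacetylide 3 (not isolated)
Conditions: Et2NH, n-BuLi (3.0 equiv each), THF, 0 °C; 1, 0 °C; then 2, −78 → 0 °C; aq. NH4Cl
Reagents that add atoms: none
Why: LiNEt2 converts the chloroacetal by successive loss of methanol and HCl and a final deprotonation into lithium methoxyacetylide, whose 1,2-addition to the aldehyde (acetylide addition) gives the propargylic alcohol as a racemate, the carbinol centre being removed in step 2.

Step 2
Reactants: 4 1-methoxyhex-1-yn-3-ol
Product: 5 1-methoxyhex-1-yn-3-one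
Conditions: activated MnO2 (excess), CH2Cl2, rt; filtration, used promptly
Reagents that add atoms: none
Why: MnO2 oxidation of a propargylic alcohol proceeds under neutral heterogeneous conditions and therefore spares the acid-labile ynol ether, which would otherwise hydrate or rearrange (Meyer–Schuster type).

Step 3
Reactants: 6 phloroglucinol; 7 butyronitrile
Product: 9 1-(2,4,6-trihydroxyphenyl)butan-1-one, via ketiminium chloride 8 (not isolated)
Conditions: ZnCl2, HCl (g), Et2O, 0 °C; then H2O, reflux
Reagents that add atoms: water O
Why: Hoesch reaction, in which the nitrilium species acylates the very electron-rich ring once because the precipitating ketiminium salt is deactivated towards a second attack, and hydrolysis releases the aryl ketone.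

Step 4
Reactants: 9 1-(2,4,6-trihydroxyphenyl)butan-1-one
Product: 10 5-butanoyl-2,4,6-trihydroxybenzene-1,3-dicarbaldehyde
Conditions: Cl2CHOMe (5 equiv), TiCl4 (6 equiv), CH2Cl2, 0 °C → rt; then 2 M HCl, 0 °C
Reagents that add atoms: dichloromethyl methyl ether COC(Cl)Cl; water O
Why: Rieche formylation, in which the TiCl4-activated chloro ether attacks the two remaining ring positions (each ortho or para to all three hydroxyls) through titanium phenoxides while the chelated ketone stays inert, and hydrolysis of the α-chloro ethers gives both aldehydes.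

Step 5
Reactants: 10 5-butanoyl-2,4,6-trihydroxybenzene-1,3-dicarbaldehyde
Product: 11 2,4,6-tris(benzyloxy)-5-butanoylbenzene-1,3-dicarbaldehyde
Conditions: BnBr (3.6 equiv), K2CO3, DMF, 60 °C
Reagents that add atoms: benzyl bromide BrCc1ccccc1
Why: Williamson etherification in a dipolar aprotic solvent, where only O-alkylation is possible because every ring carbon is substituted; the benzyl ethers block coumarin or chromene formation in step 6 and are removable by hydrogenolysis at the end.

Step 6
Reactants: 11 2,4,6-tris(benzyloxy)-5-butanoylbenzene-1,3-dicarbaldehyde; 12 methyl 3-oxopentanoate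
Product: 13 dimethyl 2,2'-{[2,4,6-tris(benzyloxy)-5-butanoyl-1,3-phenylene]dimethanylylidene}bis(3-oxopentanoate) (mixture of alkene isomers)
Conditions: 12 (2.5 equiv), piperidine (cat.), AcOH (cat.), toluene, reflux, Dean–Stark trap
Reagents that add atoms: none
Why: Knoevenagel condensation with azeotropic removal of water, in which the two aldehydes (made more electrophilic by the acyl-substituted ring) react whereas the di-ortho-substituted aryl ketone does not; the alkene geometry is irrelevant.

Step 7
Reactants: 13 bis(alkylidene keto ester)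
Product: 14 dimethyl 2,2'-{[2,4,6-tris(benzyloxy)-5-butanoyl-1,3-phenylene]bis(methylene)}bis(3-oxopentanoate) (mixture of diastereomers)
Conditions: Hantzsch ester (diethyl 2,6-dimethyl-1,4-dihydropyridine-3,5-dicarboxylate, 2.4 equiv), toluene, 80 °C
Reagents that add atoms: none
Why: Transfer hydrogenation (conjugate reduction), in which the dihydropyridine delivers hydride only to the β-carbon of the doubly activated alkene and leaves ketones, esters and benzyl ethers untouched; the two new α-centres are uncontrolled and are erased in step 8.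

Step 8
Reactants: 14 bis(β-keto ester)
Product: 15 dimethyl 2,2'-{[2,4,6-tris(benzyloxy)-5-butanoyl-1,3-phenylene]bis(methylene)}bis[3-(trimethylsilyloxy)pent-2-enoate] (enol ether geometry not defined)
Conditions: Me3SiCl (3 equiv), Et3N (3.5 equiv), toluene, rt; filtration under argon
Reagents that add atoms: chlorotrimethylsilane C[Si](C)(C)Cl
Why: Soft enolisation and O-silylation of a β-keto ester gives the 3-silyloxy-2-enoate, while the non-activated aryl ketone is not silylated by this reagent pair.

Step 9
Reactants: 15 bis(3-silyloxy-2-enoate)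
Product: 16 1,3,5-tris(benzyloxy)-2,4-bis{[(3Z)-1-methoxy-1,3-bis(trimethylsilyloxy)penta-1,3-dien-2-yl]methyl}-6-[1-(trimethylsilyloxy)but-1-en-1-yl]benzene (ketene acetal and butenyl geometry not defined; used crude)
Conditions: LiN(i-Pr)2 (3.5 equiv), THF, −78 °C; then Me3SiCl (4 equiv), −78 → 0 °C
Reagents that add atoms: chlorotrimethylsilane C[Si](C)(C)Cl
Why: γ-Deprotonation of each 3-silyloxy-2-enoate gives the extended ester dienolate, which is O-silylated to the 1-methoxy-1,3-bis(silyloxy)diene (the standard two-stage preparation of such dienes); the more acidic aryl ketone is deprotonated as well and is deliberately converted into its silyl enol ether by the excess reagents.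

Step 10
Reactants: 16 bis-diene; 5 1-methoxyhex-1-yn-3-one (2.4 equiv)
Product: 18 agrimol C tribenzyl ether (the three central-ring hydroxyls as benzyl ethers), via twofold cycloadduct 17 (not isolated)
Conditions: Me3SiOTf (0.4 equiv), CH2Cl2, −78 → 0 °C; then 1 M HCl, THF, 0 °C → rt
Reagents that add atoms: none
Why: Proposed new method: O-silylation of the ynone by Me3SiOTf gives a 1-methoxy-3-silyloxy propargyl/allenyl cation whose methoxy-bearing carbon is attacked by the methyl-bearing terminus of each bis(silyloxy)diene (vinylogous Mukaiyama–Michael addition, forming C3–C4), and the central carbon of the resulting silyloxyallene then adds to the dioxy-stabilised allyl cation at the former ketene acetal carbon (forming C5–C6) with release of Me3SiOTf, so that the overall event is a stepwise, polarity-matched [4+2] cycloaddition. The closest known reaction type is the Diels–Alder benzannulation of 1-alkoxy-1,3-bis(silyloxy)dienes with acetylenic esters and ketones that lack a donor substituent, the donor-substituted alkyne being the new element. Each side ring closes in the six-membered [4+2] mode (four diene carbons plus the two alkyne carbons, the alternative closure at the other cation terminus being a four-membered ring), after which acid expels methoxytrimethylsilane from the mixed ketal at C6, the C3 hydrogen moves to oxygen and the remaining silyl ethers are hydrolysed to the arene. The C3 and C6 centres of 17 are formed without control and both become aromatic carbons, so no stereochemical element has to be set. The step needs regioselectivity (OMe next to CH3, butyryl next to the new C6 hydroxyl), which follows from the nucleophilic CH terminus of the diene meeting the electrophilic OMe-bearing alkyne carbon, and it needs the [4+2] rather than the [3+3] mode, which the arylmethyl group on the central diene carbon secures because attack through that carbon could not lead to an arene. The hindered and less nucleophilic silyl enol ether of the central butyryl group is a spectator and returns to the ketone in the acidic work-up.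

Step 11
Reactants: 18 agrimol C tribenzyl ether
Product: 19 agrimol C
Conditions: H2 (1 atm), 10% Pd/C, EtOAc–MeOH, rt; stopped after uptake of three equivalents
Reagents that add atoms: none
Why: Hydrogenolysis of aryl benzyl ethers under neutral conditions at ambient pressure, under which the diarylmethane bridges, the aryl methyl ethers and the hydrogen-bonded aryl ketones are expected to persist.

**Compound list**

1 | chloroacetaldehyde dimethyl acetal | COC(CCl)OC | starting material
2 | butanal | CCCC=O | starting material
3 | lithium methoxyacetylide | [Li]C#COC | intermediate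
4 | 1-methoxyhex-1-yn-3-ol (racemic) | CCCC(O)C#COC | intermediate
5 | 1-methoxyhex-1-yn-3-one | CCCC(=O)C#COC | intermediate
6 | phloroglucinol | Oc1cc(O)cc(O)c1 | starting material
7 | butyronitrile | CCCC#N | starting material
8 | 1-(2,4,6-trihydroxyphenyl)butan-1-iminium chloride | CCCC(=[NH2+])c1c(O)cc(O)cc1O.[Cl-] | intermediate
9 | 1-(2,4,6-trihydroxyphenyl)butan-1-one | CCCC(=O)c1c(O)cc(O)cc1O | intermediate
10 | 5-butanoyl-2,4,6-trihydroxybenzene-1,3-dicarbaldehyde | CCCC(=O)c1c(O)c(C=O)c(O)c(C=O)c1O | intermediate
11 | 2,4,6-tris(benzyloxy)-5-butanoylbenzene-1,3-dicarbaldehyde | CCCC(=O)c1c(OCc2ccccc2)c(C=O)c(OCc2ccccc2)c(C=O)c1OCc1ccccc1 | intermediate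
12 | methyl 3-oxopentanoate | CCC(=O)CC(=O)OC | starting material
13 | dimethyl 2,2'-{[2,4,6-tris(benzyloxy)-5-butanoyl-1,3-phenylene]dimethanylylidene}bis(3-oxopentanoate), alkene geometry not defined | CCCC(=O)c1c(OCc2ccccc2)c(C=C(C(=O)CC)C(=O)OC)c(OCc2ccccc2)c(C=C(C(=O)CC)C(=O)OC)c1OCc1ccccc1 | intermediate
14 | dimethyl 2,2'-{[2,4,6-tris(benzyloxy)-5-butanoyl-1,3-phenylene]bis(methylene)}bis(3-oxopentanoate), mixture of diastereomers | CCCC(=O)c1c(OCc2ccccc2)c(CC(C(=O)CC)C(=O)OC)c(OCc2ccccc2)c(CC(C(=O)CC)C(=O)OC)c1OCc1ccccc1 | intermediate
15 | dimethyl 2,2'-{[2,4,6-tris(benzyloxy)-5-butanoyl-1,3-phenylene]bis(methylene)}bis[3-(trimethylsilyloxy)pent-2-enoate], enol ether geometry not defined | CCCC(=O)c1c(OCc2ccccc2)c(CC(C(=O)OC)=C(CC)O[Si](C)(C)C)c(OCc2ccccc2)c(CC(C(=O)OC)=C(CC)O[Si](C)(C)C)c1OCc1ccccc1 | intermediate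
16 | 1,3,5-tris(benzyloxy)-2,4-bis{[(3Z)-1-methoxy-1,3-bis(trimethylsilyloxy)penta-1,3-dien-2-yl]methyl}-6-[1-(trimethylsilyloxy)but-1-en-1-yl]benzene, ketene acetal and butenyl geometry not defined | CCC=C(O[Si](C)(C)C)c1c(OCc2ccccc2)c(CC(=C(OC)O[Si](C)(C)C)/C(O[Si](C)(C)C)=C/C)c(OCc2ccccc2)c(CC(=C(OC)O[Si](C)(C)C)/C(O[Si](C)(C)C)=C/C)c1OCc1ccccc1 | intermediate
17 | twofold cycloadduct: each arm a 5-butanoyl-4,6-dimethoxy-3-methyl-2,6-bis(trimethylsilyloxy)cyclohexa-1,4-dien-1-ylmethyl group on the central ring of 16, mixture of diastereomers | CCC=C(O[Si](C)(C)C)c1c(OCc2ccccc2)c(CC2=C(O[Si](C)(C)C)C(C)C(OC)=C(C(=O)CCC)C2(OC)O[Si](C)(C)C)c(OCc2ccccc2)c(CC2=C(O[Si](C)(C)C)C(C)C(OC)=C(C(=O)CCC)C2(OC)O[Si](C)(C)C)c1OCc1ccccc1 | intermediate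
18 | agrimol C tribenzyl ether (benzyl ethers on the three central-ring oxygens) | CCCC(=O)c1c(OCc2ccccc2)c(Cc2c(O)c(C)c(OC)c(C(=O)CCC)c2O)c(OCc2ccccc2)c(Cc2c(O)c(C)c(OC)c(C(=O)CCC)c2O)c1OCc1ccccc1 | intermediate
19 | agrimol C | CCCC(=O)c1c(O)c(Cc2c(O)c(C)c(OC)c(C(=O)CCC)c2O)c(O)c(Cc2c(O)c(C)c(OC)c(C(=O)CCC)c2O)c1O | target

**Step count and risks**

Total step count: 11. Longest linear sequence: 9 steps (steps 3 to 11, from phloroglucinol); the ynone branch (steps 1 and 2) joins at step 10.

Steps most likely to fail:

1. Step 10. The silyl-activated alkoxyalkyne may oligomerise or hydrate faster than it is attacked, the dienes may simply be protodesilylated back to 14, or the first C–C bond may form without ring closure. The fallback uses only known reactions; it sets out from 9 and comes back at 19.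
   - Twofold O-benzylation of 9 (BnBr, K2CO3, acetone, reflux) should leave the chelated hydroxyl free and give 1-[2,4-bis(benzyloxy)-6-hydroxyphenyl]butan-1-one F1.
   - Iodination ortho to that hydroxyl (N-iodosuccinimide, CH2Cl2) gives 1-[4,6-bis(benzyloxy)-2-hydroxy-3-iodophenyl]butan-1-one F2.
   - O-Methylation (MeI, K2CO3, DMF) gives 1-[4,6-bis(benzyloxy)-3-iodo-2-methoxyphenyl]butan-1-one F3.
   - Suzuki–Miyaura methylation (trimethylboroxine, Pd(PPh3)4, K2CO3, dioxane, 100 °C) gives 1-[4,6-bis(benzyloxy)-2-methoxy-3-methylphenyl]butan-1-one F4.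
   - Hydrogenolysis (H2, Pd/C, EtOAc) gives the side-ring monomer 1-(4,6-dihydroxy-2-methoxy-3-methylphenyl)butan-1-one F5.
   - Mannich aminomethylation at its only free ring position (aqueous CH2O, Me2NH, EtOH) gives 1-{5-[(dimethylamino)methyl]-4,6-dihydroxy-2-methoxy-3-methylphenyl}butan-1-one F6.
   - Heating two equivalents of F6 with one of 9 (dioxane, reflux) releases dimethylamine to form the ortho-quinone methide, which alkylates both free positions of 9 and delivers 19 directly.

2. Step 6. Condensation at aldehydes that are each flanked by two benzyloxy groups may stall after the first arm, or the adduct may take up a second keto ester by Michael addition. The fallback sets out from 11 and comes back at 14.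
   - Reductive alkylation of 2,2-dimethyl-1,3-dioxane-4,6-dione with 11 (Hantzsch ester, L-proline cat., EtOH, rt), helped by the much higher acidity of this partner, should give 5,5'-{[2,4,6-tris(benzyloxy)-5-butanoyl-1,3-phenylene]bis(methylene)}bis(2,2-dimethyl-1,3-dioxane-4,6-dione) F7.
   - Methanolysis (MeOH, reflux) opens both dioxanedione rings with loss of acetone to 2,2'-{[2,4,6-tris(benzyloxy)-5-butanoyl-1,3-phenylene]bis(methylene)}bis(3-methoxy-3-oxopropanoic acid) F8.
   - Its magnesium salt (MgCl2, Et3N, THF) is acylated by 1-propanoylimidazole with loss of CO2 (decarboxylative Claisen condensation) to give 14.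

3. Step 4. The second formylation may stop at the monoaldehyde because the ring then carries two acyl groups, or the Lewis acid may trigger condensation at the ketone side chain. The fallback sets out from 6 and comes back at 10, with the order of the two acylation events reversed.
   - Vilsmeier–Haack diformylation of phloroglucinol (POCl3, DMF, dioxane; then H2O) gives 2,4,6-trihydroxybenzene-1,3-dicarbaldehyde F9.
   - Friedel–Crafts acylation of its remaining ring position (butanoyl chloride, AlCl3, nitrobenzene, 60 °C) gives 10; step 3 and compound 9 are then not needed.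

Further compounds
F1 | step 10 | 1-[2,4-bis(benzyloxy)-6-hydroxyphenyl]butan-1-one | CCCC(=O)c1c(O)cc(OCc2ccccc2)cc1OCc1ccccc1
F2 | step 10 | 1-[4,6-bis(benzyloxy)-2-hydroxy-3-iodophenyl]butan-1-one | CCCC(=O)c1c(O)c(I)c(OCc2ccccc2)cc1OCc1ccccc1
F3 | step 10 | 1-[4,6-bis(benzyloxy)-3-iodo-2-methoxyphenyl]butan-1-one | CCCC(=O)c1c(OC)c(I)c(OCc2ccccc2)cc1OCc1ccccc1
F4 | step 10 | 1-[4,6-bis(benzyloxy)-2-methoxy-3-methylphenyl]butan-1-one | CCCC(=O)c1c(OC)c(C)c(OCc2ccccc2)cc1OCc1ccccc1
F5 | step 10 | 1-(4,6-dihydroxy-2-methoxy-3-methylphenyl)butan-1-one | CCCC(=O)c1c(OC)c(C)c(O)cc1O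
F6 | step 10 | 1-{5-[(dimethylamino)methyl]-4,6-dihydroxy-2-methoxy-3-methylphenyl}butan-1-one | CCCC(=O)c1c(OC)c(C)c(O)c(CN(C)C)c1O
F7 | step 6 | 5,5'-{[2,4,6-tris(benzyloxy)-5-butanoyl-1,3-phenylene]bis(methylene)}bis(2,2-dimethyl-1,3-dioxane-4,6-dione) | CCCC(=O)c1c(OCc2ccccc2)c(CC2C(=O)OC(C)(C)OC2=O)c(OCc2ccccc2)c(CC2C(=O)OC(C)(C)OC2=O)c1OCc1ccccc1
F8 | step 6 | 2,2'-{[2,4,6-tris(benzyloxy)-5-butanoyl-1,3-phenylene]bis(methylene)}bis(3-methoxy-3-oxopropanoic acid), mixture of diastereomers | CCCC(=O)c1c(OCc2ccccc2)c(CC(C(=O)O)C(=O)OC)c(OCc2ccccc2)c(CC(C(=O)O)C(=O)OC)c1OCc1ccccc1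
F9 | step 4 | 2,4,6-trihydroxybenzene-1,3-dicarbaldehyde | O=Cc1c(O)cc(O)c(C=O)c1O
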